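**Retrosynthetic overview**
1. 25 ⇐ 24 ⇐ 23 ⇐ 22: global desilylation; epoxidation of C8=C9 anti to a 7β-silyloxy group (the oxirane is the last ring formed).
2. 22 ⇐ 21 ⇐ 20 ⇐ 19 ⇐ 15: C7 is oxidised to the enone and reduced to the equatorial 7β-alcohol; 19 is the 6-O-aroyl ester of jaeschkeanadiol 15.
3. 15 ⇐ 13: one-flask cationic bicyclisation of an acyclic farnesane-type hydroxy ketone. The C6–C10 bond closes first (cyclopentane, Prins attack of the 6E alkene on the aluminium-bound C10 ketone, which creates the tertiary carbinol), then the C1–C7 bond (cycloheptene, allylsilane capture of the tertiary cation). Farnesane numbering; these are the two bonds of the farnesyl → daucane cyclisation.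
4. 13 ⇐ 5 + 12: asymmetric Ni/Cr alkenylation. 5 comes from but-2-yn-1-ol (hydrosilylation, Claisen); 12 from prop-2-yn-1-ol and 3-methylbutan-2-one.

Assumption: the presumed biosynthesis is taken as the farnesyl-derived cationic closure of the C6–C10 and C1–C7 bonds to the dauc-8-ene-4β,6α-diol (jaeschkeanadiol) core, followed by 6-O-acylation, C7 hydroxylation and 8,9-epoxidation.

Ring compounds use daucane numbering (C1 angular methyl carbon, C4 isopropyl carbinol, C5 ring-fusion CH, C6 ester carbon, C7 carbinol, C8/C9 oxirane carbons).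

**Route**

Step 1
Reactants: 1 but-2-yn-1-ol
Product: 2 (Z)-3-(triethylsilyl)but-2-en-1-ol
Conditions: Et3SiH (1.2 equiv), [Cp*Ru(MeCN)3]PF6 (1 mol%), CH2Cl2, 0 → 23 °C
Reagents that add atoms: triethylsilane CC[SiH](CC)CC
Why: cationic ruthenium-catalysed trans-hydrosilylation of a propargylic alcohol places silicon on the alkyne carbon distal to the hydroxyl, giving the γ-silyl allylic alcohol needed for the Claisen step (its alkene geometry is of no later consequence).

Step 2
Reactants: 2 (Z)-3-(triethylsilyl)but-2-en-1-ol; 3 ethyl vinyl ether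
Product: 5 3-methyl-3-(triethylsilyl)pent-4-enal (racemic), via allyl vinyl ether 4 (not isolated)
Conditions: Pd(OAc)2 (2 mol%), 1,10-phenanthroline (2 mol%), neat 3, 23 °C; evaporate; PhMe, 150 °C, sealed tube
Reagents that add atoms: none
Why: palladium-diacetate-catalysed vinyl transfer followed by thermal Claisen rearrangement moves the allyl unit to the silyl-bearing carbon, creating the tertiary allylsilane and a β-silyl aldehyde that cannot undergo Peterson elimination.

Step 3
Reactants: 6 prop-2-yn-1-ol
Product: 8 (E)-3-iodo-2-methylprop-2-en-1-ol, via alkenylalane 7 (not isolated)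
Conditions: AlMe3 (3 equiv), Cp2ZrCl2 (0.25 equiv), CH2Cl2, 0 → 23 °C; then I2, THF, −30 → 0 °C
Reagents that add atoms: trimethylaluminium C[Al](C)C; iodine II
Why: zirconium-catalysed Negishi carboalumination adds methyl and aluminium syn across the alkyne, and iodinolysis with retention fixes the E trisubstituted alkenyl iodide.

Step 4
Reactants: 8 (E)-3-iodo-2-methylprop-2-en-1-ol
Product: 9 (E)-3-bromo-1-iodo-2-methylprop-1-ene
Conditions: CBr4, PPh3, CH2Cl2, 0 °C
Reagents that add atoms: carbon tetrabromide BrC(Br)(Br)Br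
Why: Appel bromination converts the primary allylic alcohol into the bromide without touching the alkenyl iodide or its geometry.

Step 5
Reactants: 10 3-methylbutan-2-one; 9 (E)-3-bromo-1-iodo-2-methylprop-1-ene
Product: 12 (E)-7-iodo-2,6-dimethylhept-6-en-3-one, via lithium enolate 11 (not isolated)
Conditions: LiN(iPr)2 (LDA, 1.05 equiv), THF, −78 °C; then 9, DMPU, −78 → −20 °C
Reagents that add atoms: none
Why: kinetic deprotonation occurs at the methyl group of the isopropyl methyl ketone and the enolate is alkylated by the reactive allylic bromide (SN2), leaving the alkenyl iodide intact.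

Step 6
Reactants: 5 3-methyl-3-(triethylsilyl)pent-4-enal; 12 (E)-7-iodo-2,6-dimethylhept-6-en-3-one
Product: 13 (6E,8S)-8-hydroxy-2,6,10-trimethyl-10-(triethylsilyl)dodeca-6,11-dien-3-one (both C10 epimers)
Conditions: CrCl2 (3 equiv), NiCl2 (2 mol%), chiral oxazoline–sulfonamide ligand of the Kishi type (3.3 equiv, the enantiomer that gives the S carbinol), Et3N, THF, 23 °C
Reagents that add atoms: none
Why: the Nozaki–Hiyama–Kishi reaction adds the alkenylchromium species to the aldehyde only (the hindered ketone is untouched) with retention of the E geometry, and the chiral ligand on chromium sets the S carbinol; the silyl-bearing centre stays racemic and is destroyed in step 7.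

Step 7
Reactants: 13 (6E,8S)-8-hydroxy-2,6,10-trimethyl-10-(triethylsilyl)dodeca-6,11-dien-3-one
Product: 15 jaeschkeanadiol [(3R,3aS,4S,8aR)-6,8a-dimethyl-3-(propan-2-yl)-1,2,3,3a,4,5,8,8a-octahydroazulene-3,4-diol; 1β-Me 4β-OH 5α-H 6α-OH dauc-8-ene], via cyclopentyl cation 14 (not isolated)
Conditions: MeAlCl2 (2.5 equiv), CH2Cl2 (0.005 M), −78 → −30 °C; then aq. Rochelle salt
Reagents that add atoms: none
Why: Proposed new method: MeAlCl2 turns the carbinol into an aluminium alkoxide that binds the ketone, so the carbonyl is delivered to the alkene face that carries this oxygen in the conformer of least allylic 1,3-strain (carbinol H eclipsing the alkene); Markovnikov attack of the E alkene closes the cyclopentane and sets C4 (oxygen held syn to O-6 by the aluminium bridge, isopropyl turned away from the side chain) and C5, and the tertiary cation 14 is then captured on its opposite face by the allylsilane, which sits on the other side of the alkene plane, giving the trans ring fusion, the C1 quaternary centre and, after loss of silicon, the C8=C9 alkene; the closest known reaction types are the MeAlCl2-mediated Prins cyclisation of γ,δ-unsaturated ketones to cyclopentyl cations and the Hosomi–Sakurai termination of cation–olefin cyclisations.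

Step 8
Reactants: 16 4-hydroxybenzoic acid
Product: 18 4-[(tert-butyldimethylsilyl)oxy]benzoyl chloride, via bis-silyl compound 17 (not isolated)
Conditions: t-BuMe2SiCl (2.1 equiv), imidazole (2.2 equiv), CH2Cl2, 23 °C; filter; then (COCl)2 (1.2 equiv), DMF (cat.), 0 → 23 °C; concentrate
Reagents that add atoms: tert-butyldimethylsilyl chloride CC(C)(C)[Si](C)(C)Cl; oxalyl chloride O=C(Cl)C(Cl)=O
Why: double silylation masks the phenol, and the silyl ester is converted directly into the acid chloride by the Vilsmeier-type reagent from oxalyl chloride and DMF while the aryl silyl ether survives.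

Step 9
Reactants: 15 jaeschkeanadiol; 18 4-[(tert-butyldimethylsilyl)oxy]benzoyl chloride
Product: 19 jaeschkeanadiol 6-O-[4-(tert-butyldimethylsilyloxy)benzoate] (O-silyl ferutinin)
Conditions: Et3N (3 equiv), DMAP (0.5 equiv), CH2Cl2, 0 → 40 °C
Reagents that add atoms: none
Why: DMAP-catalysed acylation takes place at the secondary equatorial 6α-hydroxyl only, the tertiary 4β-hydroxyl being inert under these conditions.

Step 10
Reactants: 19 O-silyl ferutinin
Product: 20 7α-hydroxy derivative of 19 (4β,7α-dihydroxy-dauc-8-en-6α-yl 4-silyloxybenzoate)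
Conditions: SeO2 (0.5 equiv), t-BuOOH (3 equiv), CH2Cl2, 23 °C
Reagents that add atoms: selenium dioxide O=[Se]=O; tert-butyl hydroperoxide CC(C)(C)OO
Why: the Riley/Sharpless allylic oxidation (ene reaction then [2,3]-sigmatropic shift) attacks the ring CH2 on the more substituted alkene terminus (C7; CH2 before CH3) and returns the double bond to C8=C9; the axial 7α-alcohol expected is of no consequence because C7 is oxidised next.

Step 11
Reactants: 20 7α-hydroxy ester
Product: 21 8-en-7-one (4β-hydroxy-7-oxo-dauc-8-en-6α-yl 4-silyloxybenzoate)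
Conditions: Dess–Martin periodinane (1.5 equiv), NaHCO3, CH2Cl2, 23 °C
Reagents that add atoms: none
Why: Dess–Martin oxidation converts the secondary allylic alcohol (and any over-oxidised material already present) into the single enone without affecting the tertiary alcohol, ester or silyl ether.

Step 12
Reactants: 21 8-en-7-one
Product: 22 7β-hydroxy ester (4β,7β-dihydroxy-dauc-8-en-6α-yl 4-silyloxybenzoate)
Conditions: NaBH4, CeCl3·7H2O, MeOH, −78 °C
Reagents that add atoms: none
Why: Luche 1,2-reduction delivers hydride along the axial trajectory on the α face, giving the equatorial 7β-alcohol trans to the equatorial 6α-ester.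

Step 13
Reactants: 22 7β-hydroxy ester
Product: 23 7β-triethylsilyl ether of 22
Conditions: Et3SiCl (1.5 equiv), imidazole (3 equiv), DMAP (0.1 equiv), DMF, 23 °C
Reagents that add atoms: chlorotriethylsilane CC[Si](Cl)(CC)CC
Why: silylation of the secondary allylic alcohol (the tertiary alcohol does not react) removes its hydrogen-bond directing effect and places a bulky group on the β side of the alkene.

Step 14
Reactants: 23 7β-triethylsilyl ether
Product: 24 8α,9α-epoxide of 23
Conditions: mCPBA (1.5 equiv), NaHCO3, CH2Cl2, 0 °C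
Reagents that add atoms: 3-chloroperoxybenzoic acid OOC(=O)c1cccc(Cl)c1
Why: Prilezhaev epoxidation of the only alkene occurs on the α face, anti to the allylic silyloxy group and to the axial C1 methyl, setting C8 and C9.

Step 15
Reactants: 24 8α,9α-epoxide
Product: 25 target CNP0290052.1 (8α,9α-epoxy-4β,7β-dihydroxydaucan-6α-yl 4-hydroxybenzoate)
Conditions: Bu4NF (2.5 equiv), AcOH (2.5 equiv), THF, 0 °C
Reagents that add atoms: none
Why: fluoride cleaves the aryl silyl ether and the triethylsilyl ether in one operation, the acetic acid buffer preventing Payne rearrangement of the trans epoxy alcohol and acyl migration.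

**Compound list**
1 | but-2-yn-1-ol | CC#CCO | starting material
2 | (Z)-3-(triethylsilyl)but-2-en-1-ol | C/C(=C/CO)[Si](CC)(CC)CC | intermediate
3 | ethyl vinyl ether | CCOC=C | starting material
4 | (Z)-triethyl[4-(vinyloxy)but-2-en-2-yl]silane (allyl vinyl ether) | C=COC/C=C(/C)[Si](CC)(CC)CC | intermediate
5 | 3-methyl-3-(triethylsilyl)pent-4-enal (racemic) | O=CCC(C)(C=C)[Si](CC)(CC)CC | intermediate
6 | prop-2-yn-1-ol | C#CCO | starting material
7 | dimethylaluminium (E)-3-(dimethylalumanyl)-2-methylprop-2-en-1-olate (alkenylalane) | C[Al](C)/C=C(\C)CO[Al](C)C | intermediate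
8 | (E)-3-iodo-2-methylprop-2-en-1-ol | OC/C(C)=C/I | intermediate
9 | (E)-3-bromo-1-iodo-2-methylprop-1-ene | BrC/C(C)=C/I | intermediate
10 | 3-methylbutan-2-one | CC(=O)C(C)C | starting material
11 | lithium 3-methylbut-1-en-2-olate | [Li]OC(=C)C(C)C | intermediate
12 | (E)-7-iodo-2,6-dimethylhept-6-en-3-one | CC(C)C(=O)CC/C(C)=C/I | intermediate
13 | (6E,8S)-8-hydroxy-2,6,10-trimethyl-10-(triethylsilyl)dodeca-6,11-dien-3-one (C10 epimers) | C=CC(C)([Si](CC)(CC)CC)C[C@H](O)/C=C(\C)CCC(=O)C(C)C | intermediate
14 | monocyclic tertiary cyclopentyl cation (drawn without aluminium) | CC(C)[C@]1(O)CC[C+](C)[C@H]1[C@@H](O)CC(C)([Si](CC)(CC)CC)C=C | intermediate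
15 | jaeschkeanadiol, (3R,3aS,4S,8aR)-6,8a-dimethyl-3-(propan-2-yl)-1,2,3,3a,4,5,8,8a-octahydroazulene-3,4-diol | CC(C)[C@]1(O)CC[C@]2(C)CC=C(C)C[C@H](O)[C@H]21 | intermediate
16 | 4-hydroxybenzoic acid | OC(=O)c1ccc(O)cc1 | starting material
17 | tert-butyldimethylsilyl 4-[(tert-butyldimethylsilyl)oxy]benzoate | CC(C)(C)[Si](C)(C)OC(=O)c1ccc(O[Si](C)(C)C(C)(C)C)cc1 | intermediate
18 | 4-[(tert-butyldimethylsilyl)oxy]benzoyl chloride | O=C(Cl)c1ccc(O[Si](C)(C)C(C)(C)C)cc1 | intermediate
19 | jaeschkeanadiol 6-O-[4-(tert-butyldimethylsilyloxy)benzoate] | CC(C)[C@]1(O)CC[C@]2(C)CC=C(C)C[C@H](OC(=O)c3ccc(O[Si](C)(C)C(C)(C)C)cc3)[C@H]21 | intermediate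
20 | 4β,7α-dihydroxy-dauc-8-en-6α-yl 4-(tert-butyldimethylsilyloxy)benzoate | CC(C)[C@]1(O)CC[C@]2(C)CC=C(C)[C@H](O)[C@H](OC(=O)c3ccc(O[Si](C)(C)C(C)(C)C)cc3)[C@H]21 | intermediate
21 | 4β-hydroxy-7-oxo-dauc-8-en-6α-yl 4-(tert-butyldimethylsilyloxy)benzoate | CC(C)[C@]1(O)CC[C@]2(C)CC=C(C)C(=O)[C@H](OC(=O)c3ccc(O[Si](C)(C)C(C)(C)C)cc3)[C@H]21 | intermediate
22 | 4β,7β-dihydroxy-dauc-8-en-6α-yl 4-(tert-butyldimethylsilyloxy)benzoate | CC(C)[C@]1(O)CC[C@]2(C)CC=C(C)[C@@H](O)[C@H](OC(=O)c3ccc(O[Si](C)(C)C(C)(C)C)cc3)[C@H]21 | intermediate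
23 | 4β-hydroxy-7β-(triethylsilyloxy)-dauc-8-en-6α-yl 4-(tert-butyldimethylsilyloxy)benzoate | CC(C)[C@]1(O)CC[C@]2(C)CC=C(C)[C@@H](O[Si](CC)(CC)CC)[C@H](OC(=O)c3ccc(O[Si](C)(C)C(C)(C)C)cc3)[C@H]21 | intermediate
24 | 8α,9α-epoxy-4β-hydroxy-7β-(triethylsilyloxy)daucan-6α-yl 4-(tert-butyldimethylsilyloxy)benzoate | CC(C)[C@]1(O)CC[C@]2(C)C[C@@H]3O[C@]3(C)[C@@H](O[Si](CC)(CC)CC)[C@H](OC(=O)c3ccc(O[Si](C)(C)C(C)(C)C)cc3)[C@H]21 | intermediate
25 | CNP0290052.1, 8α,9α-epoxy-4β,7β-dihydroxydaucan-6α-yl 4-hydroxybenzoate | CC(C)[C@]1(O)CC[C@]2(C)C[C@@H]3O[C@]3(C)[C@@H](O)[C@H](OC(=O)c3ccc(O)cc3)[C@H]21 | target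

**Step count and risks**

Total step count: 15. Longest linear sequence: 12 steps (6 → 8 → 9 → 12 → 13 → 15 → 19 → 20 → 21 → 22 → 23 → 24 → 25, that is steps 3–7 and 9–15).

Step 7 (bicyclisation) is the most likely to fail. Cation 14 may lose a proton, take up chloride or undergo a 1,2-hydride shift before the seven-membered ring closes, and the isopropyl ketone is a weak electrophile. The fallback sets out from 13 and separates the two ring closures. Me2AlCl (1.1 equiv, CH2Cl2, −78 °C), which scavenges protons and does not sustain the cation, stops the sequence at the type-2 carbonyl-ene product, the methylenecyclopentane diol F1. Markovnikov addition of dry HCl (CH2Cl2, −78 °C) to the exocyclic alkene gives the tertiary chloride F2. Ionisation of F2 with TiCl4 (CH2Cl2, −78 °C) in a separate intramolecular Hosomi–Sakurai alkylation closes the cycloheptene and comes back to the route at 15. Here the ring fusion is no longer tied to the alkene geometry and may need separation of isomers.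

Step 10 (allylic oxidation) is second. C7 lies next to the ester-bearing carbon, so oxidation of the C8 methyl group may compete. The fallback sets out from 15 and brings the C7 oxygen in by enolate-type chemistry. Dess–Martin oxidation gives the β,γ-unsaturated 6-ketone F3. TMSOTf/Et3N (CH2Cl2, 0 °C) gives the bis-silyl dienol ether F4, the 4-hydroxyl being masked at the same time so that retro-aldol cleavage is excluded. Rubottom oxidation (dimethyldioxirane, acetone, −40 °C; then citric acid) gives the α-ketol F5. Acid-catalysed α-ketol (enediol) isomerisation (PPTS, PhMe, 60 °C) moves the carbonyl into conjugation and gives the 6α-hydroxy-8-en-7-one F6. Acylation of F6 with 18 (Et3N, DMAP, CH2Cl2) comes back to the route at 21.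

Step 6 (asymmetric coupling) is third. The coupling itself is reliable, but the enantioselectivity with a β-quaternary aldehyde may be modest. The fallback sets out from 12 and replaces chromium by an alkenylzinc addition. Ketalisation (ethylene glycol, TsOH, benzene, reflux) gives the dioxolane F7. Iodine–lithium exchange (tert-butyllithium, Et2O, −78 °C), transmetallation with ZnBr2 and amino-alcohol-catalysed addition to 5 (morpholinoisoborneol, the enantiomer that gives the S carbinol, hexane/PhMe, 0 °C) gives the protected allylic alcohol F8. PPTS in wet acetone (40 °C) frees the ketone and comes back to the route at 13.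

**Further compounds**
F1 | step 7 | methylenecyclopentane diol (type-2 ene product; 4β-OH 5α-H and S carbinol as in 15, exocyclic C1 methylene) | CC(C)[C@]1(O)CCC(=C)[C@H]1[C@@H](O)CC(C)([Si](CC)(CC)CC)C=C
F2 | step 7 | tertiary chloride from F1 (C1 chloride, both epimers) | CC(C)[C@]1(O)CCC(C)(Cl)[C@H]1[C@@H](O)CC(C)([Si](CC)(CC)CC)C=C
F3 | step 10 | 4β-hydroxy-dauc-8-en-6-one | CC(C)[C@]1(O)CC[C@]2(C)CC=C(C)CC(=O)[C@H]21
F4 | step 10 | 4β,6-bis(trimethylsilyloxy)-dauca-6,8-diene | CC(C)[C@]1(O[Si](C)(C)C)CC[C@]2(C)CC=C(C)C=C(O[Si](C)(C)C)[C@H]21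
F5 | step 10 | 4β,7-dihydroxy-dauc-8-en-6-one (C7 epimers) | CC(C)[C@]1(O)CC[C@]2(C)CC=C(C)C(O)C(=O)[C@H]21
F6 | step 10 | 4β,6α-dihydroxy-dauc-8-en-7-one | CC(C)[C@]1(O)CC[C@]2(C)CC=C(C)C(=O)[C@H](O)[C@H]21
F7 | step 6 | 2-[(E)-4-iodo-3-methylbut-3-enyl]-2-(propan-2-yl)-1,3-dioxolane | CC(C)C1(CC/C(C)=C/I)OCCO1
F8 | step 6 | ethylene ketal of 13 (S carbinol, E alkene) | C=CC(C)([Si](CC)(CC)CC)C[C@H](O)/C=C(\C)CCC1(C(C)C)OCCO1
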